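## Retrosynthetic overview

1. The only ring, the seven-membered α,β-unsaturated lactone, is closed last by ring-closing metathesis between an allyl group on the tertiary carbinol carbon and a 2-substituted acrylate ester on the secondary carbinol oxygen.
2. The acyclic ester comes from selective acylation of an anti-diol fragment (carrying the acetate, the E-olefin and both stereocentres) with 6-methyl-2-methylidenehept-5-enoic acid.
3. The diol comes from acid hydrolysis (inversion at the tertiary carbon) of a trans-epoxide made by Shi epoxidation of an E,E-triene; the triene comes from geranyl acetate by allylic hydroxylation, bromination and allyl–vinyl Stille coupling.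
4. The acid comes from diethyl malonate and 5-bromo-2-methylpent-2-ene by alkylation, half-saponification, decarboxylative Mannich methylenation and saponification.
5. Ring order: one ring only, formed in the final step.

Assumption: catalysts and reagents, including the L-sorbose-derived enantiomer of the Shi ketone, are taken as available and their preparation is not counted.

Locants C6 and C7 below refer to the deca-2,9-dienyl numbering of diol 7 (C6 = secondary carbinol, C7 = tertiary carbinol).

## Diol fragment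

Step 1
Reactants: 1 geranyl acetate, (2E)-3,7-dimethylocta-2,6-dien-1-yl acetate
Product: 2 (2E,6E)-8-hydroxy-3,7-dimethylocta-2,6-dien-1-yl acetate
Conditions: SeO2 (0.1 equiv), t-BuOOH (3 equiv), salicylic acid (0.1 equiv), CH2Cl2, rt
Reagents that add atoms: selenium dioxide, O=[Se]=O (catalytic oxygen carrier); tert-butyl hydroperoxide, CC(C)(C)OO (terminal oxidant)
Why: Sharpless-type catalytic SeO2 allylic oxidation (ene reaction then [2,3]-shift) hydroxylates the (E)-methyl of the electron-rich distal olefin, while the olefin next to the acetate is deactivated.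

Step 2
Reactants: 2 (2E,6E)-8-hydroxy-3,7-dimethylocta-2,6-dien-1-yl acetate
Product: 3 (2E,6E)-8-bromo-3,7-dimethylocta-2,6-dien-1-yl acetate
Conditions: CBr4, PPh3, CH2Cl2, 0 °C
Reagents that add atoms: tetrabromomethane, BrC(Br)(Br)Br
Why: Appel bromination of the primary allylic alcohol proceeds by SN2 at low temperature, without allylic transposition or loss of olefin geometry.

Step 3
Reactants: 3 (2E,6E)-8-bromo-3,7-dimethylocta-2,6-dien-1-yl acetate; 4 tributyl(ethenyl)stannane
Product: 5 (2E,6E)-3,7-dimethyldeca-2,6,9-trien-1-yl acetate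
Conditions: Pd2(dba)3 (2.5 mol %), P(2-furyl)3 (10 mol %), THF, 50 °C
Reagents that add atoms: none
Why: Migita–Kosugi–Stille allyl–vinyl coupling, in which zerovalent palladium inserts into the allylic C–Br bond much faster than into the allylic C–OAc bond and couples at the primary terminus, keeping the 6E geometry.

Step 4
Reactants: 5 (2E,6E)-3,7-dimethyldeca-2,6,9-trien-1-yl acetate
Product: 6 (2E)-3-methyl-5-[(2S,3S)-3-methyl-3-(prop-2-en-1-yl)oxiran-2-yl]pent-2-en-1-yl acetate
Conditions: ent-Shi ketone (1,2:4,5-di-O-isopropylidene-β-L-erythro-2,3-hexodiulo-2,6-pyranose, 0.3 equiv), Oxone (2KHSO5·KHSO4·K2SO4), K2CO3, Bu4NHSO4 (cat.), MeCN/CH2(OMe)2/aq. Na2B4O7 buffer (pH 10.5), −5 to 0 °C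
Reagents that add atoms: potassium peroxymonosulfate (active part of Oxone), [K+].[O-]S(=O)(=O)OO
Why: Shi asymmetric epoxidation, in which the chiral dioxirane attacks only the electron-rich E-trisubstituted 6,7-olefin through a spiro transition state; the L-series ketone sets both stereocentres as (6S,7S), the D-series ketone being known to give (R,R).

Step 5
Reactants: 6 (2E)-3-methyl-5-[(2S,3S)-3-methyl-3-(prop-2-en-1-yl)oxiran-2-yl]pent-2-en-1-yl acetate
Product: 7 (2E,6S,7R)-6,7-dihydroxy-3,7-dimethyldeca-2,9-dien-1-yl acetate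
Conditions: HClO4 (3% aq., cat.), THF/H2O 3:1, 0 °C
Reagents that add atoms: water, O
Why: Acid-catalysed epoxide hydrolysis, in which water attacks the protonated epoxide at the tertiary carbon from the back (7S to 7R) while the C6–O bond is untouched (6S kept), giving the anti diol.

## Acid fragment

Step 6
Reactants: 8 diethyl malonate; 9 5-bromo-2-methylpent-2-ene
Product: 10 diethyl 2-(4-methylpent-3-en-1-yl)propanedioate
Conditions: NaOEt, EtOH, reflux (8 in 1.5-fold excess)
Reagents that add atoms: none
Why: Malonic ester alkylation, an SN2 reaction of the sodium enolate at the primary homoallylic bromide.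

Step 7
Reactants: 10 diethyl 2-(4-methylpent-3-en-1-yl)propanedioate
Product: 11 2-(ethoxycarbonyl)-6-methylhept-5-enoic acid (racemic)
Conditions: KOH (1.0 equiv), EtOH, rt; then aq. HCl
Reagents that add atoms: potassium hydroxide, [K+].[OH-]
Why: Mono-saponification, which stops after one ester because the carboxylate formed retards attack on the second.

Step 8
Reactants: 11 2-(ethoxycarbonyl)-6-methylhept-5-enoic acid (racemic)
Product: 13 ethyl 6-methyl-2-methylidenehept-5-enoate, via Mannich base 12 (not isolated)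
Conditions: (CH2O)n, Et2NH, THF, reflux
Reagents that add atoms: formaldehyde (from paraformaldehyde), C=O
Why: Mannich condensation of the malonate half-ester followed by decarboxylative elimination of diethylamine gives the α-methylene ester and removes the racemic centre.

Step 9
Reactants: 13 ethyl 6-methyl-2-methylidenehept-5-enoate
Product: 14 6-methyl-2-methylidenehept-5-enoic acid
Conditions: LiOH·H2O, THF/H2O 3:1, rt; then aq. HCl to pH 3
Reagents that add atoms: lithium hydroxide, [Li+].[OH-]
Why: Ester saponification, with the α-substituted acrylate resisting conjugate addition of hydroxide at room temperature.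

## Coupling and ring closure

Step 10
Reactants: 7 (2E,6S,7R)-6,7-dihydroxy-3,7-dimethyldeca-2,9-dien-1-yl acetate; 14 6-methyl-2-methylidenehept-5-enoic acid
Product: 16 (2E,6S,7R)-1-(acetyloxy)-7-hydroxy-3,7-dimethyldeca-2,9-dien-6-yl 6-methyl-2-methylidenehept-5-enoate, via mixed anhydride 15 (not isolated)
Conditions: 14, 2,4,6-Cl3C6H2COCl, Et3N, THF, rt; then 7, DMAP, toluene, rt to 40 °C
Reagents that add atoms: none
Why: Yamaguchi esterification acylates only the secondary hydroxyl (the tertiary one is too hindered), which fixes the lactone oxygen at C6 without touching either stereocentre.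

Step 11
Reactants: 16 (2E,6S,7R)-1-(acetyloxy)-7-hydroxy-3,7-dimethyldeca-2,9-dien-6-yl 6-methyl-2-methylidenehept-5-enoate
Product: 17 (2E)-5-[(2S,3R)-3-hydroxy-3-methyl-6-(4-methylpent-3-en-1-yl)-7-oxo-2,3,4,7-tetrahydrooxepin-2-yl]-3-methylpent-2-en-1-yl acetate (CNP0314901.1)
Conditions: second-generation Grubbs catalyst (H2IMes)(PCy3)Cl2Ru=CHPh (10 mol %), toluene (2 mM), 80 °C
Reagents that add atoms: none
Why: Ring-closing metathesis, in which the catalyst loads on the only monosubstituted olefin and closes onto the 1,1-disubstituted acrylate with loss of ethene, helped by the quaternary carbinol; the trisubstituted olefins react far more slowly and no stereocentre is involved.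

## Compound list

1 | geranyl acetate, (2E)-3,7-dimethylocta-2,6-dien-1-yl acetate | CC(=O)OC/C=C(\C)CCC=C(C)C | starting material
2 | (2E,6E)-8-hydroxy-3,7-dimethylocta-2,6-dien-1-yl acetate | CC(=O)OC/C=C(\C)CC/C=C(\C)CO | intermediate
3 | (2E,6E)-8-bromo-3,7-dimethylocta-2,6-dien-1-yl acetate | CC(=O)OC/C=C(\C)CC/C=C(\C)CBr | intermediate
4 | tributyl(ethenyl)stannane | C=C[Sn](CCCC)(CCCC)CCCC | starting material
5 | (2E,6E)-3,7-dimethyldeca-2,6,9-trien-1-yl acetate | CC(=O)OC/C=C(\C)CC/C=C(\C)CC=C | intermediate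
6 | (2E)-3-methyl-5-[(2S,3S)-3-methyl-3-(prop-2-en-1-yl)oxiran-2-yl]pent-2-en-1-yl acetate | CC(=O)OC/C=C(\C)CC[C@@H]1O[C@@]1(C)CC=C | intermediate
7 | (2E,6S,7R)-6,7-dihydroxy-3,7-dimethyldeca-2,9-dien-1-yl acetate | CC(=O)OC/C=C(\C)CC[C@H](O)[C@](C)(O)CC=C | intermediate
8 | diethyl malonate | CCOC(=O)CC(=O)OCC | starting material
9 | 5-bromo-2-methylpent-2-ene | CC(C)=CCCBr | starting material
10 | diethyl 2-(4-methylpent-3-en-1-yl)propanedioate | CCOC(=O)C(CCC=C(C)C)C(=O)OCC | intermediate
11 | 2-(ethoxycarbonyl)-6-methylhept-5-enoic acid (racemic) | CCOC(=O)C(CCC=C(C)C)C(O)=O | intermediate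
12 | Mannich base, 2-[(diethylamino)methyl]-2-(ethoxycarbonyl)-6-methylhept-5-enoic acid (racemic, not isolated) | CCOC(=O)C(CN(CC)CC)(CCC=C(C)C)C(O)=O | intermediate
13 | ethyl 6-methyl-2-methylidenehept-5-enoate | CCOC(=O)C(=C)CCC=C(C)C | intermediate
14 | 6-methyl-2-methylidenehept-5-enoic acid | OC(=O)C(=C)CCC=C(C)C | intermediate
15 | mixed anhydride, 6-methyl-2-methylidenehept-5-enoic 2,4,6-trichlorobenzoic anhydride (not isolated) | C=C(CCC=C(C)C)C(=O)OC(=O)c1c(Cl)cc(Cl)cc1Cl | intermediate
16 | (2E,6S,7R)-1-(acetyloxy)-7-hydroxy-3,7-dimethyldeca-2,9-dien-6-yl 6-methyl-2-methylidenehept-5-enoate | CC(=O)OC/C=C(\C)CC[C@H](OC(=O)C(=C)CCC=C(C)C)[C@](C)(O)CC=C | intermediate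
17 | (2E)-5-[(2S,3R)-3-hydroxy-3-methyl-6-(4-methylpent-3-en-1-yl)-7-oxo-2,3,4,7-tetrahydrooxepin-2-yl]-3-methylpent-2-en-1-yl acetate | CC(=O)OC/C=C(\C)CC[C@@H]1OC(=O)C(CCC=C(C)C)=CC[C@@]1(C)O | target

## Step count

Total steps: 11. Longest linear sequence: 7 (steps 1–5, 10, 11); the acid branch is 4 steps (6–9).

## Three steps most likely to fail

**Step 11 (ring-closing metathesis).** The closure is onto a hindered, electron-poor 1,1-disubstituted olefin in a seven-membered ring, and a competing closure onto the C2=C3 olefin is conceivable. The fallback sets out from 7 and returns at 17. The secondary hydroxyl of 7 is acylated with acryloyl chloride (i-Pr2NEt, CH2Cl2, −20 °C) to give (2E,6S,7R)-1-(acetyloxy)-7-hydroxy-3,7-dimethyldeca-2,9-dien-6-yl prop-2-enoate F1. Ring-closing metathesis with the same ruthenium catalyst now joins two monosubstituted olefins and gives (2E)-5-[(2S,3R)-3-hydroxy-3-methyl-7-oxo-2,3,4,7-tetrahydrooxepin-2-yl]-3-methylpent-2-en-1-yl acetate F2. Johnson-type α-iodination (I2, pyridine, CH2Cl2) gives (2E)-5-[(2S,3R)-3-hydroxy-6-iodo-3-methyl-7-oxo-2,3,4,7-tetrahydrooxepin-2-yl]-3-methylpent-2-en-1-yl acetate F3. Negishi coupling of F3 with (4-methylpent-3-en-1-yl)zinc bromide F4 (made from 9 with Zn dust and LiCl in THF) under Pd2(dba)3/SPhos at rt installs the side chain and gives 17.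

**Step 5 (epoxide hydrolysis).** Partial SN1 character at the tertiary carbon would erode the configuration at C7, and any attack at C6 would erode ee. The fallback sets out from 5 and returns at 7. Triene 5 is epoxidised with the ordinary D-fructose-derived Shi ketone under the step 4 conditions to give the enantiomeric epoxide (2E)-3-methyl-5-[(2R,3R)-3-methyl-3-(prop-2-en-1-yl)oxiran-2-yl]pent-2-en-1-yl acetate F5. Hydroxide then opens F5 at the less hindered secondary carbon (KOH, DMSO/H2O, 100 °C), a strict SN2 inversion at C6 with C7 untouched; the acetate is cleaved as well, giving (2E,6S,7R)-3,7-dimethyldeca-2,9-diene-1,6,7-triol F6. Selective acetylation of the primary allylic hydroxyl (AcCl, 2,4,6-collidine, CH2Cl2, −78 °C) returns 7.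

**Step 4 (Shi epoxidation).** It must pick one of three olefins, it sets both stereocentres, and it depends on the less common catalyst enantiomer. The fallback sets out from 2 and returns at 6, bypassing steps 2 and 3 as well. Sharpless asymmetric epoxidation of allylic alcohol 2 (Ti(OiPr)4, L-(+)-diethyl tartrate, t-BuOOH, 4 Å molecular sieves, CH2Cl2, −20 °C) is fully site-selective and gives (2E)-5-[(2S,3S)-3-(hydroxymethyl)-3-methyloxiran-2-yl]-3-methylpent-2-en-1-yl acetate F7. Triflation (Tf2O, 2,6-lutidine, CH2Cl2, −78 °C) gives (2E)-3-methyl-5-[(2S,3S)-3-methyl-3-{[(trifluoromethanesulfonyl)oxy]methyl}oxiran-2-yl]pent-2-en-1-yl acetate F8, which is not isolated. Direct displacement of the triflate with lithium divinylcuprate (CH2=CH)2CuLi in Et2O at −78 °C, where the allylic acetate and the epoxide are left alone, gives 6.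

## Further compounds

F1 | step 11 | (2E,6S,7R)-1-(acetyloxy)-7-hydroxy-3,7-dimethyldeca-2,9-dien-6-yl prop-2-enoate | CC(=O)OC/C=C(\C)CC[C@H](OC(=O)C=C)[C@](C)(O)CC=C
F2 | step 11 | (2E)-5-[(2S,3R)-3-hydroxy-3-methyl-7-oxo-2,3,4,7-tetrahydrooxepin-2-yl]-3-methylpent-2-en-1-yl acetate | CC(=O)OC/C=C(\C)CC[C@@H]1OC(=O)C=CC[C@@]1(C)O
F3 | step 11 | (2E)-5-[(2S,3R)-3-hydroxy-6-iodo-3-methyl-7-oxo-2,3,4,7-tetrahydrooxepin-2-yl]-3-methylpent-2-en-1-yl acetate | CC(=O)OC/C=C(\C)CC[C@@H]1OC(=O)C(I)=CC[C@@]1(C)O
F4 | step 11 | (4-methylpent-3-en-1-yl)zinc bromide | CC(C)=CCC[Zn]Br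
F5 | step 5 | (2E)-3-methyl-5-[(2R,3R)-3-methyl-3-(prop-2-en-1-yl)oxiran-2-yl]pent-2-en-1-yl acetate | CC(=O)OC/C=C(\C)CC[C@H]1O[C@]1(C)CC=C
F6 | step 5 | (2E,6S,7R)-3,7-dimethyldeca-2,9-diene-1,6,7-triol | OC/C=C(\C)CC[C@H](O)[C@](C)(O)CC=C
F7 | step 4 | (2E)-5-[(2S,3S)-3-(hydroxymethyl)-3-methyloxiran-2-yl]-3-methylpent-2-en-1-yl acetate | CC(=O)OC/C=C(\C)CC[C@@H]1O[C@@]1(C)CO
F8 | step 4 | (2E)-3-methyl-5-[(2S,3S)-3-methyl-3-{[(trifluoromethanesulfonyl)oxy]methyl}oxiran-2-yl]pent-2-en-1-yl acetate | CC(=O)OC/C=C(\C)CC[C@@H]1O[C@@]1(C)COS(=O)(=O)C(F)(F)F
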